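**Retrosynthetic overview**
1. The strategy rests on ring C of the upper flavan unit (O1–C2–C3–C4–C4a–C8a). C4 is a diarylmethine carbon bonded to C4a of the phloroglucinol ring A and to C8 of the catechin unit, and it lies β to the oxygen-bearing C2. C2–C3–C4 is therefore an enal carried on catechin C8, and C4a/O1 are the ortho carbon and the oxygen of a 3,5-dioxygenated phenol.
2. Target 18 ⇐ nona-O-benzyl ether 17 (hydrogenolysis) ⇐ keto-phenol 14 (ring C reclosed, C2–H set 2,4-cis by ionic hydrogenation) ⇐ lactone 11 + aryllithium 13 (C2–aryl bond, ring B).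
3. Lactone 11 ⇐ lactol 10 ⇐ enal 7 + phenol 8 by amine-catalysed Friedel–Crafts alkylation/hemiacetalisation (C4–C4a and O1–C2; sets C4).
4. Enal 7 ⇐ 8-formyl compound 6 ⇐ 8-bromide 4 ⇐ penta-O-benzylcatechin 3 ⇐ (+)-catechin 1, which supplies both stereocentres of the lower unit.
5. Ring order: the catechin rings and ring A are bought with 1 and 8; ring C closes in step 6, opens when ring B is attached in step 8 and recloses in step 9.

Key step: step 6

Assumption: 3,5-bis(benzyloxy)phenol (8) and 4-bromo-1,2-bis(benzyloxy)benzene (12) are taken as purchasable, so phloroglucinol is not needed; lactol 10 is drawn without C2 configuration (both anomers converge in step 7) and adduct 14 as the open keto-phenol, which is assumed to outweigh its cyclic hemiketal 15.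

**Step 1**
Reactants: 1 (+)-catechin
Product: 2 5,7,3',4'-tetra-O-benzylcatechin, (2R,3S)-5,7-bis(benzyloxy)-2-[3,4-bis(benzyloxy)phenyl]chroman-3-ol
Conditions: BnBr (4.4 equiv), K2CO3, DMF, 0 °C to rt, argon
Reagents that add atoms: benzyl bromide, BrCc1ccccc1
Why: Williamson ether synthesis in which carbonate deprotonates only the four phenols, so the secondary 3-OH stays free and the mild base should leave C2 unepimerised.

**Step 2**
Reactants: 2 5,7,3',4'-tetra-O-benzylcatechin
Product: 3 penta-O-benzylcatechin, (2R,3S)-3,5,7-tris(benzyloxy)-2-[3,4-bis(benzyloxy)phenyl]chromane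
Conditions: NaH, BnBr, Bu4NI (cat.), DMF, 0 °C to rt
Reagents that add atoms: benzyl bromide, BrCc1ccccc1
Why: Williamson ether synthesis on the secondary alkoxide; with every phenol already capped, no quinone-methide ring opening can scramble C2, and the ether removes the acidic proton before the lithiation.

**Step 3**
Reactants: 3 penta-O-benzylcatechin
Product: 4 8-bromo-penta-O-benzylcatechin
Conditions: NBS (1.0 equiv), CH2Cl2, −78 °C to rt
Reagents that add atoms: N-bromosuccinimide, O=C1CCC(=O)N1Br
Why: Electrophilic aromatic bromination, which on benzylated catechins is known to go to C8 ahead of C6, the position flanked by two benzyloxy groups.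

**Step 4**
Reactants: 4 8-bromo-penta-O-benzylcatechin
Product: 6 8-formyl-penta-O-benzylcatechin, via 8-lithio-penta-O-benzylcatechin 5 (not isolated)
Conditions: n-BuLi (1.1 equiv), THF, −78 °C; then DMF, −78 to 0 °C; aq NH4Cl
Reagents that add atoms: N,N-dimethylformamide, CN(C)C=O (formyl carbon and oxygen of 6); n-butyllithium, CCCC[Li] (supplies only the lithium of intermediate 5)
Why: Bromine–lithium exchange followed by Bouveault-type formylation; the 8-lithio species of benzylated catechins is a known, configurationally innocent nucleophile at −78 °C.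

**Step 5**
Reactants: 6 8-formyl-penta-O-benzylcatechin
Product: 7 (E)-3-(penta-O-benzylcatechin-8-yl)prop-2-enal
Conditions: Ph3P=CHCHO (1.5 equiv), toluene, 90 °C
Reagents that add atoms: (triphenylphosphoranylidene)acetaldehyde, O=CC=P(c1ccccc1)(c1ccccc1)c1ccccc1
Why: Wittig olefination with a stabilised ylide should give the E-alkene, and the vinylogous, electron-rich product aldehyde is less electrophilic than 6, which limits a second homologation.

**Step 6**
Reactants: 7 (E)-3-(penta-O-benzylcatechin-8-yl)prop-2-enal; 8 3,5-bis(benzyloxy)phenol (1.5 equiv)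
Product: 10 (4S)-5,7-bis(benzyloxy)-4-(penta-O-benzylcatechin-8-yl)chroman-2-ol (anomer mixture), via hydroxyaryl aldehyde 9 (not isolated)
Conditions: (R)-2-[diphenyl(trimethylsilyloxy)methyl]pyrrolidine (20 mol%), PhCO2H (20 mol%), toluene (0.5–1 M), rt to 40 °C
Reagents that add atoms: none
Why: This is the known diarylprolinol silyl ether-catalysed Friedel–Crafts alkylation/hemiacetalisation of electron-rich phenols with enals: the amine condenses with 7 to the E,s-trans iminium ion, an ortho carbon of 8 (the two positions flanked by OH and OBn are equivalent) adds to the β-carbon to form C4–C4a, and rearomatisation, enamine protonation and hydrolysis release aldehyde 9 and the catalyst. Ring C then closes by 6-exo-trig addition of the phenolic oxygen to the aldehyde carbonyl (O1–C2), giving the chroman-2-ol, whose C2 configuration is irrelevant because step 7 removes it. C4 is set by the catalyst: the diphenyl(silyloxy)methyl group covers one face of the iminium ion, and the R-configured pyrrolidine is chosen because the S-catalyst adds nucleophiles to β-aryl enals in the sense that would give the 4R epimer; the nearest catechin stereocentre is four bonds from C4 and should only modulate the diastereomer ratio. The step needs ortho-carbon selectivity on 8 over para-carbon and oxygen attack, which should follow from delivery assisted by the free phenolic OH as in the known dialkoxyphenol cases, from the reversibility of oxa-Michael addition, and from lactol formation, open only to the ortho adduct. The rate is the weak point, since the 2,4,6-trioxygenated, di-ortho-substituted aryl group makes the iminium ion a poor electrophile; hence the high concentration, acid co-catalyst and mild warming.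

**Step 7**
Reactants: 10 (4S)-chroman-2-ol
Product: 11 (4S)-5,7-bis(benzyloxy)-4-(penta-O-benzylcatechin-8-yl)chroman-2-one
Conditions: (n-Pr4N)RuO4 (5 mol%), NMO (1.5 equiv), 4 Å MS, CH2Cl2, rt
Reagents that add atoms: none
Why: Ley–Griffith oxidation of a lactol to the lactone under neutral conditions that benzyl ethers and electron-rich arenes tolerate; C4 is not α to the carbonyl and cannot epimerise.

**Step 8**
Reactants: 11 (4S)-chroman-2-one; 12 4-bromo-1,2-bis(benzyloxy)benzene
Product: 14 (3S)-3-[2,4-bis(benzyloxy)-6-hydroxyphenyl]-1-[3,4-bis(benzyloxy)phenyl]-3-(penta-O-benzylcatechin-8-yl)propan-1-one, via 3,4-bis(benzyloxy)phenyllithium 13 (not isolated)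
Conditions: 12, n-BuLi, THF, −78 °C; then slow cannulation (1.1 equiv) into 11, THF, −78 °C; aq NH4Cl
Reagents that add atoms: n-butyllithium, CCCC[Li] (supplies only the lithium of intermediate 13; none of its atoms remain in 14)
Why: Bromine–lithium exchange and nucleophilic acyl substitution on the aryl ester-type lactone, whose collapse releases a phenoxide and a 3,4-dialkoxyphenyl ketone that is less electrophilic than the lactone, so single addition should prevail when the aryllithium is added to the lactone.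

**Step 9**
Reactants: 14 keto-phenol
Product: 17 (2S,4S)-5,7-bis(benzyloxy)-2-[3,4-bis(benzyloxy)phenyl]-4-(penta-O-benzylcatechin-8-yl)chromane (2,4-cis), via cyclic hemiketal 15 (not isolated), via oxocarbenium ion 16 (not isolated)
Conditions: Et3SiH (5 equiv), CF3CO2H, CH2Cl2, −40 to 0 °C
Reagents that add atoms: none
Why: Ionic hydrogenation in which acid closes 14 to hemiketal 15 and ionises it to the aryl-stabilised oxocarbenium ion 16; the silane should deliver hydride to C2 from the face opposite the C4 substituent, which is held pseudo-axial by peri strain with the C5 benzyloxy group, so the C2 aryl group ends cis to the C4 aryl group.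

**Step 10**
Reactants: 17 nona-O-benzyl ether
Product: 18 target, (2R,3S)-2-(3,4-dihydroxyphenyl)-8-[(2S,4S)-2-(3,4-dihydroxyphenyl)-5,7-dihydroxychroman-4-yl]chroman-3,5,7-triol
Conditions: H2 (1 atm), Pd(OH)2/C, THF–MeOH, rt, degassed solvents
Reagents that add atoms: none
Why: Catalytic hydrogenolysis removes all nine benzyl ethers under neutral conditions that are standard for benzylated proanthocyanidins and leave the flavan C2–O1 bonds and the four stereocentres untouched.

**Compound list**
1 | (+)-catechin | Oc1cc(O)c2c(c1)O[C@H](c1ccc(O)c(O)c1)[C@@H](O)C2 | starting material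
2 | 5,7,3',4'-tetra-O-benzylcatechin | c3c(OCc9ccccc9)cc(OCc9ccccc9)c4c3O[C@H](c6ccc(OCc9ccccc9)c(OCc9ccccc9)c6)[C@@H](O)C4 | intermediate
3 | penta-O-benzylcatechin | c3c(OCc9ccccc9)cc(OCc9ccccc9)c4c3O[C@H](c6ccc(OCc9ccccc9)c(OCc9ccccc9)c6)[C@@H](OCc9ccccc9)C4 | intermediate
4 | 8-bromo-penta-O-benzylcatechin | Brc3c(OCc9ccccc9)cc(OCc9ccccc9)c4c3O[C@H](c6ccc(OCc9ccccc9)c(OCc9ccccc9)c6)[C@@H](OCc9ccccc9)C4 | intermediate
5 | 8-lithio-penta-O-benzylcatechin | [Li]c3c(OCc9ccccc9)cc(OCc9ccccc9)c4c3O[C@H](c6ccc(OCc9ccccc9)c(OCc9ccccc9)c6)[C@@H](OCc9ccccc9)C4 | intermediate (not isolated)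
6 | 8-formyl-penta-O-benzylcatechin | O=Cc3c(OCc9ccccc9)cc(OCc9ccccc9)c4c3O[C@H](c6ccc(OCc9ccccc9)c(OCc9ccccc9)c6)[C@@H](OCc9ccccc9)C4 | intermediate
7 | (E)-3-(penta-O-benzylcatechin-8-yl)prop-2-enal | O=C/C=C/c3c(OCc9ccccc9)cc(OCc9ccccc9)c4c3O[C@H](c6ccc(OCc9ccccc9)c(OCc9ccccc9)c6)[C@@H](OCc9ccccc9)C4 | intermediate (key-step precursor)
8 | 3,5-bis(benzyloxy)phenol | Oc1cc(OCc2ccccc2)cc(OCc2ccccc2)c1 | starting material
9 | (3S)-3-[2,4-bis(benzyloxy)-6-hydroxyphenyl]-3-(penta-O-benzylcatechin-8-yl)propanal | O=CC[C@@H](c1c(O)cc(OCc9ccccc9)cc1OCc9ccccc9)c3c(OCc9ccccc9)cc(OCc9ccccc9)c4c3O[C@H](c6ccc(OCc9ccccc9)c(OCc9ccccc9)c6)[C@@H](OCc9ccccc9)C4 | intermediate (not isolated)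
10 | (4S)-5,7-bis(benzyloxy)-4-(penta-O-benzylcatechin-8-yl)chroman-2-ol, anomer mixture | O(Cc9ccccc9)c1cc(OCc9ccccc9)c2c(c1)OC(O)C[C@@H]2c3c(OCc9ccccc9)cc(OCc9ccccc9)c4c3O[C@H](c6ccc(OCc9ccccc9)c(OCc9ccccc9)c6)[C@@H](OCc9ccccc9)C4 | intermediate (key-step product)
11 | (4S)-5,7-bis(benzyloxy)-4-(penta-O-benzylcatechin-8-yl)chroman-2-one | O(Cc9ccccc9)c1cc(OCc9ccccc9)c2c(c1)OC(=O)C[C@@H]2c3c(OCc9ccccc9)cc(OCc9ccccc9)c4c3O[C@H](c6ccc(OCc9ccccc9)c(OCc9ccccc9)c6)[C@@H](OCc9ccccc9)C4 | intermediate
12 | 4-bromo-1,2-bis(benzyloxy)benzene | Brc1ccc(OCc2ccccc2)c(OCc2ccccc2)c1 | starting material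
13 | 3,4-bis(benzyloxy)phenyllithium | [Li]c1ccc(OCc2ccccc2)c(OCc2ccccc2)c1 | intermediate (not isolated)
14 | (3S)-3-[2,4-bis(benzyloxy)-6-hydroxyphenyl]-1-[3,4-bis(benzyloxy)phenyl]-3-(penta-O-benzylcatechin-8-yl)propan-1-one | O=C(c1ccc(OCc9ccccc9)c(OCc9ccccc9)c1)C[C@@H](c1c(O)cc(OCc9ccccc9)cc1OCc9ccccc9)c3c(OCc9ccccc9)cc(OCc9ccccc9)c4c3O[C@H](c6ccc(OCc9ccccc9)c(OCc9ccccc9)c6)[C@@H](OCc9ccccc9)C4 | intermediate
15 | (4S)-5,7-bis(benzyloxy)-2-[3,4-bis(benzyloxy)phenyl]-4-(penta-O-benzylcatechin-8-yl)chroman-2-ol (cyclic hemiketal) | O(Cc9ccccc9)c1cc(OCc9ccccc9)c2c(c1)OC(O)(c1ccc(OCc9ccccc9)c(OCc9ccccc9)c1)C[C@@H]2c3c(OCc9ccccc9)cc(OCc9ccccc9)c4c3O[C@H](c6ccc(OCc9ccccc9)c(OCc9ccccc9)c6)[C@@H](OCc9ccccc9)C4 | intermediate (not isolated)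
16 | (4R)-5,7-bis(benzyloxy)-2-[3,4-bis(benzyloxy)phenyl]-4-(penta-O-benzylcatechin-8-yl)-3,4-dihydrochromenylium (oxocarbenium ion) | O(Cc9ccccc9)c1cc(OCc9ccccc9)c2c(c1)[O+]=C(c1ccc(OCc9ccccc9)c(OCc9ccccc9)c1)C[C@@H]2c3c(OCc9ccccc9)cc(OCc9ccccc9)c4c3O[C@H](c6ccc(OCc9ccccc9)c(OCc9ccccc9)c6)[C@@H](OCc9ccccc9)C4 | intermediate (not isolated)
17 | (2S,4S)-5,7-bis(benzyloxy)-2-[3,4-bis(benzyloxy)phenyl]-4-(penta-O-benzylcatechin-8-yl)chromane | O(Cc9ccccc9)c1cc(OCc9ccccc9)c2c(c1)O[C@H](c1ccc(OCc9ccccc9)c(OCc9ccccc9)c1)C[C@@H]2c3c(OCc9ccccc9)cc(OCc9ccccc9)c4c3O[C@H](c6ccc(OCc9ccccc9)c(OCc9ccccc9)c6)[C@@H](OCc9ccccc9)C4 | intermediate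
18 | (2R,3S)-2-(3,4-dihydroxyphenyl)-8-[(2S,4S)-2-(3,4-dihydroxyphenyl)-5,7-dihydroxychroman-4-yl]chroman-3,5,7-triol (CNP0180676.1) | Oc1cc(O)c2c(c1)O[C@H](c1ccc(O)c(O)c1)C[C@@H]2c1c(O)cc(O)c2c1O[C@H](c1ccc(O)c(O)c1)[C@@H](O)C2 | target

**Step count**
Total: 10 steps. Longest linear sequence: 10 steps, from (+)-catechin 1 to 18; fragments 8 and 12 enter as purchased compounds.

**Steps most likely to fail**

Step 6. The conjugate addition may be too slow because the trioxygenated, di-ortho-substituted aryl group deactivates the iminium ion; para attack on the phenol or weak facial control by the catalyst are further risks. The fallback sets out from aldehyde 6 and returns at lactone 11. Knoevenagel condensation of 6 with Meldrum's acid (pyrrolidinium acetate, benzene, rt to 50 °C) would give the arylidene Meldrum's acid F1, a much stronger acceptor than the iminium ion. Treatment of F1 with phenol 8 and Yb(OTf)3 (10 mol%) in MeNO2 is a known route to 4-substituted 3,4-dihydrocoumarins: Friedel–Crafts conjugate addition at the ortho carbon, acylation of the phenolic oxygen with loss of acetone, and decarboxylation. It would give 11 directly, together with the C4 epimer of the lactone F2. The two are diastereomers and would be separated by chromatography; C4 is then steered only by the catechin unit, so the ratio cannot be predicted, and step 7 is skipped.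

Step 9. The ionic hydrogenation may over-reduce through ring-opened benzylic cations to a 1,3-diarylpropane, may give insufficient 2,4-cis selectivity, or may erode C4 if the flav-2-ene formed by proton loss from 16 disproportionates to a flavylium ion. The fallback sets out from ketone 14 and returns at 17, avoiding cationic intermediates. Corey–Bakshi–Shibata reduction with (S)-Me-CBS oxazaborolidine and excess BH3·SMe2 (the phenol consumes hydride) in THF at −20 °C should give, under reagent control, the (1R)-carbinol F4. Mitsunobu cyclisation (PPh3, DIAD, THF, 0 °C) then lets the phenol displace the activated benzylic oxygen with inversion, closing ring C as the (2S)-flavan 17.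

Step 8. The aryllithium may add twice, to the ketone released when the tetrahedral adduct collapses, or may enolise the lactone instead of adding. The fallback sets out from lactone 11 and returns at ketone 14. Aminolysis of 11 with MeNH(OMe)·HCl and i-PrMgCl (THF, −20 °C) would open it to the phenolic Weinreb amide F3. Treatment of F3 with 2.2 equiv of aryllithium 13 (the first equivalent forms the phenoxide) gives a chelated tetrahedral adduct that persists until the quench, so 14 should form without over-addition.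

**Further compounds**
F1 | step 6 | 5-[(penta-O-benzylcatechin-8-yl)methylidene]-2,2-dimethyl-1,3-dioxane-4,6-dione | CC1(C)OC(=O)C(=Cc3c(OCc9ccccc9)cc(OCc9ccccc9)c4c3O[C@H](c6ccc(OCc9ccccc9)c(OCc9ccccc9)c6)[C@@H](OCc9ccccc9)C4)C(=O)O1
F2 | step 6 | (4R)-5,7-bis(benzyloxy)-4-(penta-O-benzylcatechin-8-yl)chroman-2-one (C4 epimer of 11) | O(Cc9ccccc9)c1cc(OCc9ccccc9)c2c(c1)OC(=O)C[C@H]2c3c(OCc9ccccc9)cc(OCc9ccccc9)c4c3O[C@H](c6ccc(OCc9ccccc9)c(OCc9ccccc9)c6)[C@@H](OCc9ccccc9)C4
F3 | step 8 | (3S)-3-[2,4-bis(benzyloxy)-6-hydroxyphenyl]-N-methoxy-N-methyl-3-(penta-O-benzylcatechin-8-yl)propanamide | CON(C)C(=O)C[C@@H](c1c(O)cc(OCc9ccccc9)cc1OCc9ccccc9)c3c(OCc9ccccc9)cc(OCc9ccccc9)c4c3O[C@H](c6ccc(OCc9ccccc9)c(OCc9ccccc9)c6)[C@@H](OCc9ccccc9)C4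
F4 | step 9 | (1R,3S)-3-[2,4-bis(benzyloxy)-6-hydroxyphenyl]-1-[3,4-bis(benzyloxy)phenyl]-3-(penta-O-benzylcatechin-8-yl)propan-1-ol | O[C@@H](c1ccc(OCc9ccccc9)c(OCc9ccccc9)c1)C[C@@H](c1c(O)cc(OCc9ccccc9)cc1OCc9ccccc9)c3c(OCc9ccccc9)cc(OCc9ccccc9)c4c3O[C@H](c6ccc(OCc9ccccc9)c(OCc9ccccc9)c6)[C@@H](OCc9ccccc9)C4
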